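Ring A is disconnected at the C1–C10 bond. In ring B the oxygenated carbon C8 sits para to the quaternary carbon C5, so ring B can be carried as a 4,4-disubstituted cyclohexa-2,5-dienone whose two enone arms (C6=C7 and C9=C10) differ only through the neighbouring C4 stereocentre. A chiral primary amine converts the C2 methyl ketone of the side chain into its terminal enamine, and C1 adds to C10: one operation closes ring A cis-fused, fixes C5 and C10 and leaves the C6=C7–C8=O enone for later work at C7–C9. The precursor is (S)-4-methyl-4-(4-oxopentan-2-yl)cyclohexa-2,5-dien-1-one, assembled from dimethyl 3-methylglutarate, methylmagnesium bromide and but-3-en-2-one.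

Key step: step 10

Convention: eremophilane numbering throughout (ring A: C1–C5 and C10; ring B: C5–C10); β is the face of the C5 methyl, so the two ring A bonds at C5 and C10 are α.

Assumption: pig liver esterase gives the (R)-half-ester 2. With this antipode C4 comes out (S), as the target requires, only if the ester arm becomes the methyl ketone (C3–C2–C1) and the acid arm becomes C5; steps 2–6 are ordered accordingly.

Step 1
Reactants: 1 dimethyl 3-methylglutarate
Product: 2 (R)-5-methoxy-3-methyl-5-oxopentanoic acid
Conditions: pig liver esterase, phosphate buffer (pH 7)/MeOH 4:1, −10 °C, 1 M NaOH by pH-stat; then HCl to pH 2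
Reagents that add atoms: water, O
Why: Enzymatic desymmetrisation (esterase hydrolysis) of the prochiral diester removes one of the two enantiotopic ester groups and so sets the future C4, the only stereocentre carried from the start.

Step 2
Reactants: 2 (R)-5-methoxy-3-methyl-5-oxopentanoic acid; 3 methylmagnesium bromide
Product: 5 (S)-3-methyl-5-oxohexanoic acid, via amide acid 4 (not isolated)
Conditions: MeNHOMe·HCl (1.5 equiv), i-PrMgCl (5 equiv), THF, −20 → 0 °C; then MeMgBr (3 equiv), 0 °C; 1 M HCl
Reagents that add atoms: methylmagnesium bromide (3), C[Mg]Br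
Why: Weinreb ketone synthesis in one flask, in which the chloromagnesium amide turns the ester arm into the N-methoxy-N-methylamide while the acid arm is inert as its magnesium carboxylate, and the chelated Grignard adduct releases the methyl ketone (C1–C2) only on work-up; the stereocentre is not involved and its descriptor changes by priority alone.

Step 3
Reactants: 5 (S)-3-methyl-5-oxohexanoic acid
Product: 6 methyl (S)-3-methyl-5-oxohexanoate
Conditions: MeI, K2CO3, DMF, rt
Reagents that add atoms: iodomethane, CI
Why: Carboxylate O-alkylation (SN2 esterification) provides the enolisable methyl ester without acid that could cyclise the 5-oxo acid.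

Step 4
Reactants: 6 methyl (S)-3-methyl-5-oxohexanoate
Product: 7 methyl (S)-3-methyl-4-(2-methyl-1,3-dioxolan-2-yl)butanoate
Conditions: Me3SiOCH2CH2OSiMe3, Me3SiOTf (5 mol %), CH2Cl2, −78 → −20 °C
Reagents that add atoms: 1,2-bis(trimethylsilyloxy)ethane, C[Si](C)(C)OCCO[Si](C)(C)C
Why: Noyori ketalisation masks the methyl ketone as a base-stable dioxolane under aprotic conditions that cannot transesterify the ester.

Step 5
Reactants: 7 methyl (S)-3-methyl-4-(2-methyl-1,3-dioxolan-2-yl)butanoate
Product: 8 methyl (3S)-2,3-dimethyl-4-(2-methyl-1,3-dioxolan-2-yl)butanoate (C2 epimers)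
Conditions: LiN(i-Pr)2, THF, −78 °C; MeI, −78 → 0 °C
Reagents that add atoms: iodomethane, CI
Why: Ester enolate alkylation brings in the future C5 methyl, and the new centre may form unselectively because it becomes the non-stereogenic C5 of the dienone.

Step 6
Reactants: 8 methyl (3S)-2,3-dimethyl-4-(2-methyl-1,3-dioxolan-2-yl)butanoate
Product: 9 (3S)-2,3-dimethyl-4-(2-methyl-1,3-dioxolan-2-yl)butanal (C2 epimers)
Conditions: i-Bu2AlH (1.1 equiv), CH2Cl2, −78 °C; aq. potassium sodium tartrate
Reagents that add atoms: none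
Why: Partial hydride reduction of the α-branched methyl ester stops at the aldehyde because the aluminium hemiacetal is stable at −78 °C.

Step 7
Reactants: 9 (3S)-2,3-dimethyl-4-(2-methyl-1,3-dioxolan-2-yl)butanal; 10 but-3-en-2-one
Product: 13 4-methyl-4-[(2S)-1-(2-methyl-1,3-dioxolan-2-yl)propan-2-yl]cyclohex-2-en-1-one (C4 epimers), via enamine 11 (not isolated), via keto aldehyde 12 (not isolated)
Conditions: pyrrolidine (1.2 equiv), K2CO3, PhMe, 0 °C → rt; 10, rt; aq. AcOH/NaOAc (pH 5), rt; then KOH, MeOH, 50 °C
Reagents that add atoms: but-3-en-2-one (10), CC(=O)C=C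
Why: Robinson annulation by way of the Stork enamine (Michael addition, then intramolecular aldol condensation) builds ring B around the quaternary C5; the ring stereocentre created here is erased in step 8, and the basic cyclodehydration keeps the dioxolane so that the side-chain ketone cannot compete for the aldehyde.

Step 8
Reactants: 13 4-methyl-4-[(2S)-1-(2-methyl-1,3-dioxolan-2-yl)propan-2-yl]cyclohex-2-en-1-one
Product: 15 4-methyl-4-[(2S)-1-(2-methyl-1,3-dioxolan-2-yl)propan-2-yl]cyclohexa-2,5-dien-1-one, via silyl dienol ether 14 (not isolated)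
Conditions: LiN(i-Pr)2, Me3SiCl, THF, −78 °C; then Pd(OAc)2 (1.05 equiv), MeCN, rt
Reagents that add atoms: none
Why: Saegusa–Ito dehydrogenation, in which the only possible enolate (C5 is quaternary) is silylated and oxidised by divalent palladium to the cross-conjugated dienone, which removes the stereogenicity of C5 and merges the epimers.

Step 9
Reactants: 15 4-methyl-4-[(2S)-1-(2-methyl-1,3-dioxolan-2-yl)propan-2-yl]cyclohexa-2,5-dien-1-one
Product: 16 (S)-4-methyl-4-(4-oxopentan-2-yl)cyclohexa-2,5-dien-1-one
Conditions: 1 M HCl, THF, 0 °C; used at once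
Reagents that add atoms: water, O
Why: Acid-catalysed hydrolysis of the dioxolane unmasks the methyl ketone last and under conditions too mild for an uncatalysed enol Michael addition, so the precursor reaches the key step uncyclised.

Step 10
Reactants: 16 (S)-4-methyl-4-(4-oxopentan-2-yl)cyclohexa-2,5-dien-1-one
Product: 17 (4S,4aR,8aR)-4,4a-dimethyl-4,4a,8,8a-tetrahydronaphthalene-2,7(1H,3H)-dione (cis-fused 11,12,13-trinor-10βH-eremophil-6-ene-2,8-dione)
Conditions: 9-amino-9-deoxy-epi-quinidine or 9-amino-9-deoxy-epi-quinine (20 mol %; the appropriate pseudoenantiomer for 17), CF3CO2H (40 mol %), PhMe, 25 °C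
Reagents that add atoms: none
Why: The primary amine condenses with the C2 methyl ketone; only the terminal enamine can react (the internal one would have to close a four-membered ring), and its carbon C1 adds to C10 of the dienone with the enamine C=C inside and the C9=C10 bond outside the forming ring, a 6-(enolendo)-exo-trig closure, after which hydrolysis returns the catalyst. The closest known reactions are the enamine-catalysed desymmetrising Michael cyclisations of aldehyde-tethered 4,4-disubstituted cyclohexadienones and the cinchona-primary-amine-catalysed 6-enolendo cyclisations of methyl ketones. The new C10 centre is cis to the C5 methyl by necessity, because the three-atom tether can reach only the enone face that carries it. The configuration of C5, that is the choice of arm, is set by the catalyst, whose protonated quinuclidine binds the dienone carbonyl and holds the enamine over one arm; the resident C4 centre contributes little, since the chair leading to the natural 4,5-cis-dimethyl series (C4 methyl pseudo-axial, anti to the spectator arm) and the one leading to the trans series (C4 methyl equatorial) differ by about one gauche interaction. The step therefore needs group selectivity between the two diastereotopic enone arms; regiochemistry and ring fusion are secured by the substrate, and a single addition is guaranteed because neither enamine of the product can reach the remaining C6=C7–C8=O enone.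

Step 11
Reactants: 17 cis-fused 11,12,13-trinor-10βH-eremophil-6-ene-2,8-dione
Product: 18 2,2-(ethylenedioxy)-11,12,13-trinor-10βH-eremophil-6-en-8-one
Conditions: Me3SiOCH2CH2OSiMe3, Me3SiOTf (5 mol %), CH2Cl2, −78 °C
Reagents that add atoms: 1,2-bis(trimethylsilyloxy)ethane, C[Si](C)(C)OCCO[Si](C)(C)C
Why: Noyori ketalisation at low temperature is chemoselective for the saturated C2 ketone over the less electrophilic conjugated C8 ketone, so ring A is protected for the enolate and hydride steps that follow.

Step 12
Reactants: 18 2,2-(ethylenedioxy)-11,12,13-trinor-10βH-eremophil-6-en-8-one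
Product: 19 2,2-(ethylenedioxy)-9β-hydroxy-11,12,13-trinor-10βH-eremophil-6-en-8-one
Conditions: KN(SiMe3)2, THF, −78 °C; 2-(phenylsulfonyl)-3-phenyloxaziridine, −78 °C; aq. NH4Cl
Reagents that add atoms: 2-(phenylsulfonyl)-3-phenyloxaziridine, O=S(=O)(c1ccccc1)N1OC1c1ccccc1
Why: α′-Hydroxylation of a ketone enolate with an N-sulfonyloxaziridine: the enone can be deprotonated only at C9 (C5 is quaternary), and the oxidant should approach the cross-conjugated enolate on the convex β face, opposite ring A and anti to the pseudo-axial C5–C4 bond, to give the 9β-alcohol.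

Step 13
Reactants: 19 2,2-(ethylenedioxy)-9β-hydroxy-11,12,13-trinor-10βH-eremophil-6-en-8-one
Product: 20 2,2-(ethylenedioxy)-9β-(triethylsilyloxy)-11,12,13-trinor-10βH-eremophil-6-en-8-one
Conditions: Et3SiCl, imidazole, DMF, 0 °C → rt
Reagents that add atoms: chlorotriethylsilane, CC[Si](Cl)(CC)CC
Why: Silyl ether formation differentiates O9 from the later O8 and, because a 9β-silyloxy group cannot be axial next to the C5 methyl, holds ring B in the chair whose C5–C4 bond is axial, which is the conformational basis of steps 15, 16 and 21.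

Step 14
Reactants: 20 2,2-(ethylenedioxy)-9β-(triethylsilyloxy)-11,12,13-trinor-10βH-eremophil-6-en-8-one
Product: 21 2,2-(ethylenedioxy)-9β-(triethylsilyloxy)-11,12,13-trinor-10βH-eremophilan-8-one
Conditions: H2 (1 atm), Pd/C, EtOAc, rt
Reagents that add atoms: none
Why: Heterogeneous catalytic hydrogenation saturates the disubstituted C6=C7 bond without creating a stereocentre and leaves C7H2 as the only unencumbered α-position of the C8 ketone.

Step 15
Reactants: 21 2,2-(ethylenedioxy)-9β-(triethylsilyloxy)-11,12,13-trinor-10βH-eremophilan-8-one; 22 acetone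
Product: 23 2,2-(ethylenedioxy)-11-hydroxy-9β-(triethylsilyloxy)-7αH,10βH-eremophilan-8-one (7β side chain)
Conditions: LiN(i-Pr)2, THF, −78 °C; ZnCl2; 22, −78 → −40 °C; AcOH quench at −78 °C
Reagents that add atoms: acetone (22), CC(C)=O
Why: Directed aldol addition: kinetic deprotonation takes the C7 methylene in preference to the silyloxy-bearing C9 methine, and acetone should add to the zinc enolate anti to the axial C5–C4 bond, from the β face, giving the equatorial 7β side chain that is also the more stable aldolate.

Step 16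
Reactants: 23 2,2-(ethylenedioxy)-11-hydroxy-9β-(triethylsilyloxy)-7αH,10βH-eremophilan-8-one
Product: 24 2,2-(ethylenedioxy)-9β-(triethylsilyloxy)-7αH,10βH-eremophilane-8α,11-diol
Conditions: Me4NBH(OAc)3, MeCN/AcOH, −20 °C
Reagents that add atoms: none
Why: Hydroxyl-directed (Evans–Saksena) reduction, in which the acyloxyborohydride bound to the tertiary hydroxyl transfers hydride to C8 along the unhindered axial β trajectory, so that the 8α-hydroxyl comes out equatorial and trans to both neighbours.

Step 17
Reactants: 24 2,2-(ethylenedioxy)-9β-(triethylsilyloxy)-7αH,10βH-eremophilane-8α,11-diol; 25 angelic acid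
Product: 26 2,2-(ethylenedioxy)-11-hydroxy-9β-(triethylsilyloxy)-7αH,10βH-eremophilan-8α-yl (Z)-2-methylbut-2-enoate
Conditions: 25 (3 equiv), 2,4,6-Cl3C6H2COCl, Et3N, PhMe, rt; then 24, 80 °C
Reagents that add atoms: angelic acid (25), C/C=C(/C)C(=O)O
Why: Yamaguchi esterification through the mixed anhydride acylates the secondary 8α-hydroxyl only (the tertiary one is too hindered) and avoids the nucleophilic catalysts that isomerise an angelate to the tiglate.

Step 18
Reactants: 26 2,2-(ethylenedioxy)-11-hydroxy-9β-(triethylsilyloxy)-7αH,10βH-eremophilan-8α-yl (Z)-2-methylbut-2-enoate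
Product: 27 2,2-(ethylenedioxy)-9β-(triethylsilyloxy)-7αH,10βH-eremophil-11-en-8α-yl (Z)-2-methylbut-2-enoate
Conditions: Burgess reagent (2 equiv), PhMe, 50 °C
Reagents that add atoms: none
Why: Burgess dehydration (syn elimination of the tertiary sulfamate) should give the isopropenyl group, since six methyl hydrogens compete with one ring hydrogen and the alternative C7=C11 alkene would suffer allylic strain against the equatorial C8 ester; C7 itself is not touched.

Step 19
Reactants: 27 2,2-(ethylenedioxy)-9β-(triethylsilyloxy)-7αH,10βH-eremophil-11-en-8α-yl (Z)-2-methylbut-2-enoate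
Product: 28 2,2-(ethylenedioxy)-9β-hydroxy-7αH,10βH-eremophil-11-en-8α-yl (Z)-2-methylbut-2-enoate
Conditions: HF·pyridine, pyridine, THF, 0 °C
Reagents that add atoms: none
Why: Fluoride cleavage of the triethylsilyl ether under acidic buffering frees the 9β-hydroxyl without the base that would let the angeloyl group migrate from O8 to O9 before the oxidation.

Step 20
Reactants: 28 2,2-(ethylenedioxy)-9β-hydroxy-7αH,10βH-eremophil-11-en-8α-yl (Z)-2-methylbut-2-enoate
Product: 29 2,2-(ethylenedioxy)-9-oxo-7αH,10βH-eremophil-11-en-8α-yl (Z)-2-methylbut-2-enoate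
Conditions: Dess–Martin periodinane, CH2Cl2, 0 °C → rt
Reagents that add atoms: none
Why: Dess–Martin oxidation converts the wrongly configured 9β-alcohol into the C9 ketone under near-neutral conditions that should not epimerise the flanking C8 and C10 centres.

Step 21
Reactants: 29 2,2-(ethylenedioxy)-9-oxo-7αH,10βH-eremophil-11-en-8α-yl (Z)-2-methylbut-2-enoate
Product: 30 2,2-(ethylenedioxy)-9α-hydroxy-7αH,10βH-eremophil-11-en-8α-yl (Z)-2-methylbut-2-enoate
Conditions: Li[HB(s-Bu)3] (1.1 equiv), THF, −78 °C; aq. NH4Cl
Reagents that add atoms: none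
Why: Ketone reduction with a bulky trialkylborohydride: with the 7β-isopropenyl and 8α-ester groups equatorial, the axial approach to C9 is blocked by the syn-axial C5–C4 bond, so hydride should enter equatorially from the β face and give the axial 9α-alcohol; an acyl shift between O8 and O9 in the alkoxide would be harmless because both oxygens end as the same ester.

Step 22
Reactants: 30 2,2-(ethylenedioxy)-9α-hydroxy-7αH,10βH-eremophil-11-en-8α-yl (Z)-2-methylbut-2-enoate; 25 angelic acid
Product: 31 2,2-(ethylenedioxy)-7αH,10βH-eremophil-11-ene-8α,9α-diyl bis[(Z)-2-methylbut-2-enoate]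
Conditions: 25 (4 equiv), 2,4,6-Cl3C6H2COCl, Et3N, PhMe, rt; then 30, 90 °C
Reagents that add atoms: angelic acid (25), C/C=C(/C)C(=O)O
Why: A second Yamaguchi esterification acylates the remaining hindered axial hydroxyl and completes the 8α,9α-diester with both (Z)-configured acyl groups intact.

Step 23
Reactants: 31 2,2-(ethylenedioxy)-7αH,10βH-eremophil-11-ene-8α,9α-diyl bis[(Z)-2-methylbut-2-enoate]
Product: 32 2-oxo-7αH,10βH-eremophil-11-ene-8α,9α-diyl bis[(Z)-2-methylbut-2-enoate] (CNP0249036.1)
Conditions: 1 M HCl, THF, 0 °C → rt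
Reagents that add atoms: water, O
Why: Acid-catalysed hydrolysis of the dioxolane releases the C2 ketone under conditions mild enough for the two esters and the isopropenyl group, giving the target.

Compound list
1 | dimethyl 3-methylglutarate | COC(=O)CC(C)CC(=O)OC | starting material
2 | (R)-5-methoxy-3-methyl-5-oxopentanoic acid | C[C@H](CC(=O)O)CC(=O)OC | intermediate
3 | methylmagnesium bromide | C[Mg]Br | starting material
4 | (S)-5-[methoxy(methyl)amino]-3-methyl-5-oxopentanoic acid | C[C@H](CC(=O)O)CC(=O)N(C)OC | intermediate (not isolated)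
5 | (S)-3-methyl-5-oxohexanoic acid | C[C@H](CC(=O)O)CC(C)=O | intermediate
6 | methyl (S)-3-methyl-5-oxohexanoate | C[C@H](CC(=O)OC)CC(C)=O | intermediate
7 | methyl (S)-3-methyl-4-(2-methyl-1,3-dioxolan-2-yl)butanoate | C[C@H](CC(=O)OC)CC1(C)OCCO1 | intermediate
8 | methyl (3S)-2,3-dimethyl-4-(2-methyl-1,3-dioxolan-2-yl)butanoate (C2 epimers) | C[C@H](C(C)C(=O)OC)CC1(C)OCCO1 | intermediate
9 | (3S)-2,3-dimethyl-4-(2-methyl-1,3-dioxolan-2-yl)butanal (C2 epimers) | C[C@H](C(C)C=O)CC1(C)OCCO1 | intermediate
10 | but-3-en-2-one | CC(=O)C=C | starting material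
11 | 1-[(3S)-2,3-dimethyl-4-(2-methyl-1,3-dioxolan-2-yl)but-1-en-1-yl]pyrrolidine | C[C@H](C(C)=CN1CCCC1)CC1(C)OCCO1 | intermediate (not isolated)
12 | 2-methyl-2-[(2S)-1-(2-methyl-1,3-dioxolan-2-yl)propan-2-yl]-5-oxohexanal (C2 epimers) | C[C@H](C(C)(C=O)CCC(C)=O)CC1(C)OCCO1 | intermediate (not isolated)
13 | 4-methyl-4-[(2S)-1-(2-methyl-1,3-dioxolan-2-yl)propan-2-yl]cyclohex-2-en-1-one (C4 epimers) | C[C@H](C1(C)C=CC(=O)CC1)CC1(C)OCCO1 | intermediate
14 | trimethyl({4-methyl-4-[(2S)-1-(2-methyl-1,3-dioxolan-2-yl)propan-2-yl]cyclohexa-1,5-dien-1-yl}oxy)silane | C[C@H](C1(C)C=CC(O[Si](C)(C)C)=CC1)CC1(C)OCCO1 | intermediate (not isolated)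
15 | 4-methyl-4-[(2S)-1-(2-methyl-1,3-dioxolan-2-yl)propan-2-yl]cyclohexa-2,5-dien-1-one | C[C@H](C1(C)C=CC(=O)C=C1)CC1(C)OCCO1 | intermediate
16 | (S)-4-methyl-4-(4-oxopentan-2-yl)cyclohexa-2,5-dien-1-one | CC(=O)C[C@H](C)C1(C)C=CC(=O)C=C1 | intermediate (key-step precursor)
17 | (4S,4aR,8aR)-4,4a-dimethyl-4,4a,8,8a-tetrahydronaphthalene-2,7(1H,3H)-dione | O=C1C=C[C@@]2(C)[C@H](CC(=O)C[C@@H]2C)C1 | intermediate (key-step product)
18 | 2,2-(ethylenedioxy)-11,12,13-trinor-10βH-eremophil-6-en-8-one | O=C1C=C[C@@]2(C)[C@H](CC3(OCCO3)C[C@@H]2C)C1 | intermediate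
19 | 2,2-(ethylenedioxy)-9β-hydroxy-11,12,13-trinor-10βH-eremophil-6-en-8-one | O=C1C=C[C@@]2(C)[C@H](CC3(OCCO3)C[C@@H]2C)[C@H]1O | intermediate
20 | 2,2-(ethylenedioxy)-9β-(triethylsilyloxy)-11,12,13-trinor-10βH-eremophil-6-en-8-one | O=C1C=C[C@@]2(C)[C@H](CC3(OCCO3)C[C@@H]2C)[C@H]1O[Si](CC)(CC)CC | intermediate
21 | 2,2-(ethylenedioxy)-9β-(triethylsilyloxy)-11,12,13-trinor-10βH-eremophilan-8-one | O=C1CC[C@@]2(C)[C@H](CC3(OCCO3)C[C@@H]2C)[C@H]1O[Si](CC)(CC)CC | intermediate
22 | acetone | CC(C)=O | starting material
23 | 2,2-(ethylenedioxy)-11-hydroxy-9β-(triethylsilyloxy)-7αH,10βH-eremophilan-8-one | O=C1[C@@H](C(C)(C)O)C[C@@]2(C)[C@H](CC3(OCCO3)C[C@@H]2C)[C@H]1O[Si](CC)(CC)CC | intermediate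
24 | 2,2-(ethylenedioxy)-9β-(triethylsilyloxy)-7αH,10βH-eremophilane-8α,11-diol | O[C@@H]1[C@@H](C(C)(C)O)C[C@@]2(C)[C@H](CC3(OCCO3)C[C@@H]2C)[C@H]1O[Si](CC)(CC)CC | intermediate
25 | angelic acid, (Z)-2-methylbut-2-enoic acid | C/C=C(/C)C(=O)O | starting material
26 | 2,2-(ethylenedioxy)-11-hydroxy-9β-(triethylsilyloxy)-7αH,10βH-eremophilan-8α-yl (Z)-2-methylbut-2-enoate | C/C=C(/C)C(=O)O[C@@H]1[C@@H](C(C)(C)O)C[C@@]2(C)[C@H](CC3(OCCO3)C[C@@H]2C)[C@H]1O[Si](CC)(CC)CC | intermediate
27 | 2,2-(ethylenedioxy)-9β-(triethylsilyloxy)-7αH,10βH-eremophil-11-en-8α-yl (Z)-2-methylbut-2-enoate | C/C=C(/C)C(=O)O[C@@H]1[C@@H](C(C)=C)C[C@@]2(C)[C@H](CC3(OCCO3)C[C@@H]2C)[C@H]1O[Si](CC)(CC)CC | intermediate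
28 | 2,2-(ethylenedioxy)-9β-hydroxy-7αH,10βH-eremophil-11-en-8α-yl (Z)-2-methylbut-2-enoate | C/C=C(/C)C(=O)O[C@@H]1[C@@H](C(C)=C)C[C@@]2(C)[C@H](CC3(OCCO3)C[C@@H]2C)[C@H]1O | intermediate
29 | 2,2-(ethylenedioxy)-9-oxo-7αH,10βH-eremophil-11-en-8α-yl (Z)-2-methylbut-2-enoate | C/C=C(/C)C(=O)O[C@@H]1[C@@H](C(C)=C)C[C@@]2(C)[C@H](CC3(OCCO3)C[C@@H]2C)C1=O | intermediate
30 | 2,2-(ethylenedioxy)-9α-hydroxy-7αH,10βH-eremophil-11-en-8α-yl (Z)-2-methylbut-2-enoate | C/C=C(/C)C(=O)O[C@@H]1[C@@H](C(C)=C)C[C@@]2(C)[C@H](CC3(OCCO3)C[C@@H]2C)[C@@H]1O | intermediate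
31 | 2,2-(ethylenedioxy)-7αH,10βH-eremophil-11-ene-8α,9α-diyl bis[(Z)-2-methylbut-2-enoate] | C/C=C(/C)C(=O)O[C@@H]1[C@@H](C(C)=C)C[C@@]2(C)[C@H](CC3(OCCO3)C[C@@H]2C)[C@@H]1OC(=O)/C(C)=C\C | intermediate
32 | 2-oxo-7αH,10βH-eremophil-11-ene-8α,9α-diyl bis[(Z)-2-methylbut-2-enoate] (CNP0249036.1) | C=C(C)[C@H]1C[C@@]2(C)[C@H](CC(=O)C[C@@H]2C)[C@H](OC(=O)/C(C)=C\C)[C@@H]1OC(=O)/C(C)=C\C | target

Total step count: 23
Longest linear sequence: 23 steps (1 → 32)

Steps most likely to fail

1. Step 10. The catalyst may fail to differentiate the two enone arms, or may work against the small substrate bias, and slow enamine formation would let an unselective background cyclisation compete. The pseudoenantiomer of the amine that leads to 17 is assigned by a test reaction. The fallback changes the source of selectivity: from 16, the same C1–C10 bond would be closed through the potassium enolate (catalytic t-BuOK, t-BuOH/THF, 0 °C). Under these conditions the Michael addition is reversible and the two cis-fused products equilibrate. Because C4 is already enantiopure, the products are diastereomers, so chromatography would separate 17 from its C5,C10-bis-epimer F1, and F1 would be returned to the equilibrating conditions. The fallback rejoins the route at 17.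

2. Step 18. Elimination may run into the ring toward C7, or the tertiary sulfamate may ionise with participation of the neighbouring ester, instead of giving the terminal alkene. The fallback attaches the isopropenyl group as such and sets out from 21: palladium-catalysed α-alkenylation of the C7 lithium enolate with 2-bromopropene (LiN(SiMe3)2, Pd2(dba)3, P(t-Bu)3, PhMe) would give the 7β-isopropenyl ketone F2, the alkenyl group entering on the β face for the same reason as acetone in step 15. Reduction with NaBH4/CeCl3·7H2O in MeOH at −40 °C (axial hydride delivery) would give the 8α-alcohol F3, and Yamaguchi esterification of F3 with 25 rejoins the route at 27, replacing steps 15–18.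

3. Step 22. Acylation of the hindered axial 9α-hydroxyl may be slow, and forcing it may isomerise the (Z)-acyl group to the (E)-isomer. The fallback builds the ester on the oxygen and sets out from 30: DCC/DMAP coupling with 2-[bis(2,2,2-trifluoroethoxy)phosphoryl]propanoic acid would give the phosphonate ester F4, and Still–Gennari olefination (KN(SiMe3)2, 18-crown-6, THF, −78 °C; acetaldehyde) would form the (Z)-2-methylbut-2-enoate directly, rejoining the route at 31.

Further compounds
F1 | step 10 | C5,C10-bis-epimer of 17 (4,5-trans-dimethyl, cis-fused) | O=C1C=C[C@]2(C)[C@@H](CC(=O)C[C@@H]2C)C1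
F2 | step 18 | 2,2-(ethylenedioxy)-9β-(triethylsilyloxy)-7αH,10βH-eremophil-11-en-8-one | O=C1[C@@H](C(C)=C)C[C@@]2(C)[C@H](CC3(OCCO3)C[C@@H]2C)[C@H]1O[Si](CC)(CC)CC
F3 | step 18 | 2,2-(ethylenedioxy)-9β-(triethylsilyloxy)-7αH,10βH-eremophil-11-en-8α-ol | O[C@@H]1[C@@H](C(C)=C)C[C@@]2(C)[C@H](CC3(OCCO3)C[C@@H]2C)[C@H]1O[Si](CC)(CC)CC
F4 | step 22 | 8α-angeloyloxy-2,2-(ethylenedioxy)-7αH,10βH-eremophil-11-en-9α-yl 2-[bis(2,2,2-trifluoroethoxy)phosphoryl]propanoate | C/C=C(/C)C(=O)O[C@@H]1[C@@H](C(C)=C)C[C@@]2(C)[C@H](CC3(OCCO3)C[C@@H]2C)[C@@H]1OC(=O)C(C)P(=O)(OCC(F)(F)F)OCC(F)(F)F
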